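Ring C (C8, C9, C11, C12, C13, C14) is cut at C12–C13 and C14–C8. Both bonds form in one aminocatalytic formal inverse-demand [4+2] reaction: the E-enamine of a 4-oxobutanamide (C14, C13, C16, C15) adds to a spiro dienyl lactone (C8=C9–C11=C12), and loss of the amine leaves C8=C14. The step exploits that C12 is δ and C8 is α to the lactone carbonyl C7, and that C13–C16–C15 of ring D is a latent acyl chain. The precursor is a flat spirolactone diene carrying ring A with C5 and C10 set; the catalyst sets C13, and C8, C9 and C16 follow by substrate control.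

Key step: step 7

Remark: atoms are numbered as in ent-kaurane. Ring A = C1(=O), C2=C3, C4(Me2), C5, C10; C6 = CH2OH on C5; lactone = C10–C20H2–O–C7(=O)–C8–C9; ring C = C8, C9, C11, C12, C13, C14; ring D = C8, C14, C13, C16, C15(=O); C17 = CH2OH on C16. PMB = 4-methoxybenzyl; PMBOCH2MgCl is taken as a stock solution made from 4-methoxybenzyl chloromethyl ether and magnesium.

Step 1
Reactants: 1 4,4-dimethylcyclohexa-2,5-dien-1-one
Product: 3 (5S,6R)-6-(hydroxymethyl)-5-{[(4-methoxybenzyl)oxy]methyl}-4,4-dimethylcyclohex-2-en-1-one, via magnesium dienolate 2 (not isolated)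
Conditions: PMBOCH2MgCl (1.5 equiv), CuBr·SMe2 (5 mol %), 1-[2-(diphenylphosphino)ferrocenyl]ethyldicyclohexylphosphine (Josiphos, 6 mol %, enantiomer matched to 5S), t-BuOMe, −78 °C; then monomeric CH2O in THF, −78 → −40 °C; aq NH4Cl
Reagents that add atoms: {[(4-methoxybenzyl)oxy]methyl}magnesium chloride, COc1ccc(COC[Mg]Cl)cc1; formaldehyde, C=O
Why: Copper-catalysed asymmetric conjugate addition of a Grignard reagent should desymmetrise the dienone (the chiral diphosphine–copper complex picks one enantiotopic face and sets C5), and the dienolate is then hydroxymethylated at C10 anti to the new C5 side chain in a tandem conjugate addition–aldol reaction.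

Step 2
Reactants: 3 (5S,6R)-6-(hydroxymethyl)-5-{[(4-methoxybenzyl)oxy]methyl}-4,4-dimethylcyclohex-2-en-1-one
Product: 5 6-(hydroxymethyl)-6-(1-hydroxyprop-2-en-1-yl)-5-{[(4-methoxybenzyl)oxy]methyl}-4,4-dimethylcyclohex-2-en-1-one (C9 trans to C6 on ring A; carbinol epimers), via dilithium alkoxide enolate 4 (not isolated)
Conditions: LiN(i-Pr)2 (2.2 equiv), THF, −78 °C; then acrolein, −78 °C; aq NH4Cl
Reagents that add atoms: acrolein, C=CC=O
Why: The Fráter–Seebach-type alkoxide enolate can form only at C10 (C2 is vinylic, C4 quaternary) and should add 1,2 to acrolein in a kinetic aldol reaction from the face anti to the C5 side chain, which sets the quaternary C10 with C9 trans to C6; the carbinol centre is oxidised in step 4.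

Step 3
Reactants: 5 the diol of step 2
Product: 6 C20 O-[(diethoxyphosphoryl)acetyl] ester of 5
Conditions: (EtO)2P(O)CH2CO2H, DCC, DMAP (10 mol %), CH2Cl2, 0 °C
Reagents that add atoms: (diethoxyphosphoryl)acetic acid, CCOP(=O)(CC(=O)O)OCC
Why: Steglich esterification should acylate the primary C20 hydroxyl in preference to the more hindered secondary allylic C9 hydroxyl.

Step 4
Reactants: 6 the phosphonoacetate of step 3
Product: 8 5-ethenyl-11-{[(4-methoxybenzyl)oxy]methyl}-10,10-dimethyl-2-oxaspiro[5.5]undeca-4,8-diene-3,7-dione (spiro dienyl lactone; C5 and C10 as in 5), via vinyl ketone 7 (not isolated)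
Conditions: Dess–Martin periodinane, CH2Cl2, 0 °C; then LiCl, DBU, MeCN, 0 °C → rt
Reagents that add atoms: none
Why: Dess–Martin oxidation gives the C9 vinyl ketone, whose acyclic carbonyl (expected to be more electrophilic than the ring A enone carbonyl) is attacked by the tethered phosphonate in an intramolecular Horner–Wadsworth–Emmons reaction under Masamune–Roush conditions, closing the six-membered lactone with the cis C8=C9 geometry that the ring imposes.

Step 5
Reactants: 9 pent-4-enoyl chloride
Product: 10 N-methoxy-N-methylpent-4-enamide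
Conditions: MeNH(OMe)·HCl, pyridine, CH2Cl2, 0 °C → rt
Reagents that add atoms: N,O-dimethylhydroxylamine hydrochloride, CNOC.Cl
Why: Acylation of the amine by the acid chloride gives the Weinreb amide.

Step 6
Reactants: 10 N-methoxy-N-methylpent-4-enamide
Product: 12 N-methoxy-N-methyl-4-oxobutanamide, via ozonide 11 (not isolated)
Conditions: O3, CH2Cl2, −78 °C; then PPh3, −78 °C → rt
Reagents that add atoms: ozone, [O-][O+]=O
Why: Ozonolysis of the terminal alkene with reductive work-up gives the aldehyde and leaves the Weinreb amide untouched.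

Step 7
Reactants: 8 spiro dienyl lactone; 12 N-methoxy-N-methyl-4-oxobutanamide
Product: 14 tricyclic diene lactone (C8=C14 and C9=C11; C13 carries CH2C(=O)N(OMe)Me; ring A enone; C6 O-PMB), via aminocyclohexene adduct 13 (not isolated)
Conditions: (S)-α,α-diphenylprolinol trimethylsilyl ether (20 mol %), PhCO2H (20 mol %), toluene, 40 °C, slow addition of 12 (2.5 equiv)
Reagents that add atoms: none
Why: The amine and 12 give an E-enamine whose β-carbon C13 adds 1,6 to the unhindered vinyl terminus C12 of 8, the dienolate so formed closes on the iminium carbon C14 through C8 (Mannich), and E1cB loss of the amine from 13 (C8–H is α to the lactone carbonyl) gives 14 and returns the catalyst. The closest known reactions are the [4+2] cycloaddition of enamines with 2,4-pentadienoates followed by amine elimination and the aminocatalytic inverse-electron-demand Diels–Alder reaction of aldehydes. Only ring C is closed, as a formal [4+2] whose second bond forms by a 6-(enolexo)-exo-trig closure. C13 is the only new stereocentre that survives (C8 and C14 end sp2), and it is set by the catalyst: the CPh2OSiMe3 group shields one face of the enamine so that C12 bonds to the Si face of C13, whichever face of the diene reacts. The step needs regioselectivity (C12 not C9, C8 not C11), secured by the fully substituted C9 and by ring size, and chemoselectivity over the ring A enone, secured by its neopentyl β-carbon C3. C13–H is only vinylogously acidic and should not epimerise in the benzoate buffer.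

Step 8
Reactants: 14 tricyclic diene lactone
Product: 16 tetracyclic 9(11)-ene with C1 and C15 ketones (ring A saturated; C6 O-PMB; C5, C8, C10, C13 as in the target), via dilithium bis-enolate 15 (not isolated)
Conditions: LiBH(s-Bu)3 (2.2 equiv), THF, −78 → 0 °C; aq NH4Cl
Reagents that add atoms: none
Why: Hydride should add in conjugate fashion to C3 of the ring A enone and to C14 of the acrylate-type lactone, and the regiospecific C8 dienolate is acylated by the tethered Weinreb amide in a 5-(enolexo)-exo-trig closure whose chelated tetrahedral intermediate cannot revert by loss of an alkoxide, which closes ring D on the face dictated by C13 and sets the quaternary C8.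

Step 9
Reactants: 16 tetracyclic PMB ether
Product: 17 C6 alcohol of 16
Conditions: DDQ, CH2Cl2/pH 7 buffer, 0 °C
Reagents that add atoms: none
Why: Oxidative cleavage of the PMB ether by DDQ should free the C6 hydroxyl without touching the ketones, the lactone or the trisubstituted alkene.

Step 10
Reactants: 17 tetracyclic 9(11)-ene alcohol
Product: 18 saturated tetracyclic diketo lactone (C9–H as in the target)
Conditions: [Ir(cod)(PCy3)(py)]PF6 (15 mol %), H2 (1 atm), CH2Cl2, rt
Reagents that add atoms: none
Why: Hydroxyl-directed hydrogenation should deliver H2 to C9=C11 from the face on which C5 and its CH2OH sit (the endo face, syn to the C15–C16 bridge), which sets C9 with C10 anti to the bridge.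

Step 11
Reactants: 18 saturated tetracyclic diketo lactone
Product: 20 ring A enone (the target lacking C17), via tris-silyl derivative 19 (not isolated)
Conditions: Me3SiOTf, Et3N, CH2Cl2, 0 °C; then Pd(OAc)2, MeCN, rt; 1 M HCl, THF
Reagents that add atoms: none
Why: In this Saegusa–Ito oxidation both ketones are silylated, but only the ring A palladium enolate has a β-hydrogen it can lose (the ring D enolate would have to form an anti-Bredt bridgehead alkene at C13), so C2=C3 is restored selectively and the silyl groups fall off on acidic work-up.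

Step 12
Reactants: 20 ring A enone
Product: 22 CNP0505075.1, via bis-silyl derivative 21 (not isolated)
Conditions: Me3SiOTf, Et3N, CH2Cl2, −78 °C; then aq CH2O, Yb(OTf)3 (20 mol %), THF, rt
Reagents that add atoms: formaldehyde, C=O
Why: Mukaiyama-type hydroxymethylation of the only possible silyl enol ether (C15=C16) with aqueous formaldehyde should occur on the exo face of the bicyclo[3.2.1]octane, placing C17 exo and H16 endo as in the target, under conditions too mild for retro-aldol or dehydration.

Compound list
1 | 4,4-dimethylcyclohexa-2,5-dien-1-one | CC1(C)C=CC(=O)C=C1 | starting material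
2 | chloromagnesium dienolate of (5S)-5-{[(4-methoxybenzyl)oxy]methyl}-4,4-dimethylcyclohex-2-en-1-one | CC1(C)C=CC(O[Mg]Cl)=C[C@@H]1COCc1ccc(OC)cc1 | intermediate
3 | (5S,6R)-6-(hydroxymethyl)-5-{[(4-methoxybenzyl)oxy]methyl}-4,4-dimethylcyclohex-2-en-1-one | CC1(C)C=CC(=O)[C@@H](CO)[C@@H]1COCc1ccc(OC)cc1 | intermediate
4 | dilithium alkoxide enolate of 3 | CC1(C)C=CC(O[Li])=C(CO[Li])[C@@H]1COCc1ccc(OC)cc1 | intermediate
5 | 6-(hydroxymethyl)-6-(1-hydroxyprop-2-en-1-yl)-5-{[(4-methoxybenzyl)oxy]methyl}-4,4-dimethylcyclohex-2-en-1-one (hydroxyallyl group trans to the PMB-oxymethyl group; carbinol epimers) | CC1(C)C=CC(=O)[C@@](CO)(C(O)C=C)[C@@H]1COCc1ccc(OC)cc1 | intermediate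
6 | C20 O-[(diethoxyphosphoryl)acetyl] ester of 5 | CC1(C)C=CC(=O)[C@@](COC(=O)CP(=O)(OCC)OCC)(C(O)C=C)[C@@H]1COCc1ccc(OC)cc1 | intermediate
7 | C9 vinyl ketone from 6 | CC1(C)C=CC(=O)[C@@](COC(=O)CP(=O)(OCC)OCC)(C(=O)C=C)[C@@H]1COCc1ccc(OC)cc1 | intermediate
8 | 5-ethenyl-11-{[(4-methoxybenzyl)oxy]methyl}-10,10-dimethyl-2-oxaspiro[5.5]undeca-4,8-diene-3,7-dione (spiro centre and C11 as in SMILES) | CC1(C)C=CC(=O)[C@]2(COC(=O)C=C2C=C)[C@@H]1COCc1ccc(OC)cc1 | intermediate
9 | pent-4-enoyl chloride | C=CCCC(=O)Cl | starting material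
10 | N-methoxy-N-methylpent-4-enamide | C=CCCC(=O)N(C)OC | intermediate
11 | secondary ozonide (1,2,4-trioxolane) of 10 | CON(C)C(=O)CCC1OCOO1 | intermediate
12 | N-methoxy-N-methyl-4-oxobutanamide | O=CCCC(=O)N(C)OC | intermediate
13 | aminocyclohexene adduct: ring C closed, C14 bearing the prolinol ether nitrogen, C8–H (C8 and C14 epimers) | CC1(C)C=CC(=O)[C@]2(COC(=O)C3C(N4CCC[C@H]4C(c4ccccc4)(c4ccccc4)O[Si](C)(C)C)[C@H](CC(=O)N(C)OC)CC=C32)[C@@H]1COCc1ccc(OC)cc1 | intermediate
14 | tricyclic diene lactone (C8=C14, C9=C11; C13 bearing CH2C(=O)N(OMe)Me; ring A enone; C6 O-PMB) | CC1(C)C=CC(=O)[C@]2(COC(=O)C3=C[C@H](CC(=O)N(C)OC)CC=C32)[C@@H]1COCc1ccc(OC)cc1 | intermediate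
15 | dilithium bis-enolate (C1 enolate and C7/C8 dienolate) of reduced 14 | CC1(C)CC=C(O[Li])[C@]2(COC(O[Li])=C3C[C@H](CC(=O)N(C)OC)CC=C32)[C@@H]1COCc1ccc(OC)cc1 | intermediate
16 | tetracyclic 9(11)-ene, C1 and C15 ketones, 7,20-lactone, C6 O-PMB | CC1(C)CCC(=O)[C@]2(COC(=O)[C@@]34C[C@@H](CC=C32)CC4=O)[C@@H]1COCc1ccc(OC)cc1 | intermediate
17 | C6 alcohol of 16 | CC1(C)CCC(=O)[C@]2(COC(=O)[C@@]34C[C@@H](CC=C32)CC4=O)[C@@H]1CO | intermediate
18 | saturated tetracyclic diketo lactone with C9–H set | CC1(C)CCC(=O)[C@]2(COC(=O)[C@@]34C[C@@H](CC[C@H]32)CC4=O)[C@@H]1CO | intermediate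
19 | tris(trimethylsilyl) derivative of 18 (C1 and C15 silyl enol ethers, C6 silyl ether) | CC1(C)CC=C(O[Si](C)(C)C)[C@]2(COC(=O)[C@@]34C[C@@H](CC[C@H]32)C=C4O[Si](C)(C)C)[C@@H]1CO[Si](C)(C)C | intermediate
20 | ring A enone: the target lacking C17 | CC1(C)C=CC(=O)[C@]2(COC(=O)[C@@]34C[C@@H](CC[C@H]32)CC4=O)[C@@H]1CO | intermediate
21 | bis(trimethylsilyl) derivative of 20 (C15 silyl enol ether, C6 silyl ether) | CC1(C)C=CC(=O)[C@]2(COC(=O)[C@@]34C[C@@H](CC[C@H]32)C=C4O[Si](C)(C)C)[C@@H]1CO[Si](C)(C)C | intermediate
22 | CNP0505075.1 | CC1(C)C=CC(=O)[C@]2(COC(=O)[C@@]34C[C@@H](CC[C@H]32)[C@H](CO)C4=O)[C@@H]1CO | target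

Total step count: 12. Longest linear sequence: 10 steps (steps 1–4 and 7–12).

Steps most likely to fail

Step 7. The hindered prolinol-derived enamine may add too slowly to the weakly electrophilic dienyl lactone, so that self-aldol of 12 or arrest of the catalyst at the adduct stage takes over. Fallback, from 8 and 12: 12 is condensed with (S)-2-(methoxymethyl)pyrrolidine over 4 Å molecular sieves to the preformed E-enamine F4, which is heated with 8 in MeCN at 60 °C to give the aminocyclohexene F5. Buffered AcOH/NaOAc then eliminates the auxiliary, and the route is rejoined at 14. Stereocontrol at C13 then rests on a stoichiometric chiral enamine instead of catalyst turnover.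

Step 10. Hydrogen may be delivered to the exo face (sterically easier, and possibly directed by the C1 ketone), or the hindered alkene may not react, giving poor facial selectivity at C9. Fallback, from 14: the alkene is reduced before ring D exists. DDQ should give the diene alcohol F6. [Ir(cod)(PCy3)(py)]PF6 under H2 (50 bar) should then reduce C2=C3, C8=C14 and C9=C11 with delivery from the C5 face of the still unbridged ring C, giving the saturated tricycle F7. LiN(i-Pr)2 (3.5 equiv, THF, −78 → 0 °C) then closes ring D by enolate acylation of the Weinreb amide, and the route is rejoined at 18.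

Step 1. The α-alkoxy Grignard reagent may give poor enantioselection or competing 1,2-addition. Fallback, from 1: Rh(acac)(C2H4)2 with BINAP (enantiomer matched to R) and potassium vinyltrifluoroborate should give (R)-5-ethenyl-4,4-dimethylcyclohex-2-en-1-one F1. Ozonolysis with NaBH4 work-up at −78 °C should give (S)-5-(hydroxymethyl)-4,4-dimethylcyclohex-2-en-1-one F2. PMB trichloroacetimidate with catalytic TfOH should give the PMB ether F3. LiN(i-Pr)2 then monomeric CH2O (anti to the C5 side chain) rejoins the route at 3.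

Further compounds
F1 | step 1 | (R)-5-ethenyl-4,4-dimethylcyclohex-2-en-1-one | CC1(C)C=CC(=O)C[C@@H]1C=C
F2 | step 1 | (S)-5-(hydroxymethyl)-4,4-dimethylcyclohex-2-en-1-one | CC1(C)C=CC(=O)C[C@@H]1CO
F3 | step 1 | (S)-5-{[(4-methoxybenzyl)oxy]methyl}-4,4-dimethylcyclohex-2-en-1-one | CC1(C)C=CC(=O)C[C@@H]1COCc1ccc(OC)cc1
F4 | step 7 | E-enamine of 12 with (S)-2-(methoxymethyl)pyrrolidine | COC[C@@H]1CCCN1/C=C/CCC(=O)N(C)OC
F5 | step 7 | aminocyclohexene adduct of F4 and 8 (C8 and C14 epimers) | CC1(C)C=CC(=O)[C@]2(COC(=O)C3C(N4CCC[C@H]4COC)[C@H](CC(=O)N(C)OC)CC=C32)[C@@H]1COCc1ccc(OC)cc1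
F6 | step 10 | C6 alcohol of 14 | CC1(C)C=CC(=O)[C@]2(COC(=O)C3=C[C@H](CC(=O)N(C)OC)CC=C32)[C@@H]1CO
F7 | step 10 | saturated tricyclic hydroxy keto lactone Weinreb amide (H8 and H9 cis) | CC1(C)CCC(=O)[C@]2(COC(=O)[C@H]3C[C@H](CC(=O)N(C)OC)CC[C@H]32)[C@@H]1CO
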